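**Retrosynthetic overview**
- Feature: ring A, the benzene ring of the chroman-2-one, carries its two oxygens on C8a and C7. They are meta to each other across the lone C8–H, beside CH3 on C5 and the stereogenic C4 on C4a. The atoms C8a, C6, C5 and C4a are read as a vinylketene (C8a the C=O carbon, C6 the ketene CH), and C7–C8 as TIPSO–C≡C–H.
- Last disconnections: both Si–O bonds and the O–CH3 bond. Then pyranone ring C at O1'–C2' and C4'–C5' (C6-acetyl enol silane plus malonyl dichloride). Then C6–C6' by Stille coupling at a bromide placed para to the still free C8a–OH, and lactone ring B at O1–C2.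
- Key disconnection: ring A at C8–C8a, C6–C7 and C4a–C8a. This leads to (triisopropylsilyloxy)ethyne and an (E)-α'-diazo enone that already carries C4 with its aryl group and ester arm.
- The diazo ketone comes from the methyl enone by diazo transfer. The enone comes from a vinyl group by cross-metathesis with methacrolein, MeMgBr addition and oxidation. C4 is set by iridium-catalysed enantioconvergent allylation of an acetate enolate surrogate with the racemic aryl vinyl carbinol made from 4-hydroxybenzaldehyde.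
- Ring order: ring D (4-hydroxyphenyl) is bought, then ring A (step 10), ring B (step 12), ring C (step 15).

Key step: step 10

Remarks:
- Locants C2–C8a are those of the chroman-2-one in the target and are used for the same atoms in every precursor. Primed locants belong to the pyranone.
- TBSO = tert-butyldimethylsilyloxy, TIPSO = triisopropylsilyloxy, Ar = 4-(TBSO)phenyl.
- (S)-L = (S)-5-(dinaphtho[2,1-d:1',2'-f][1,3,2]dioxaphosphepin-4-yl)-5H-dibenzo[b,f]azepine.
- Assumption: the (S)-ligand is taken to deliver the (S)-pentenoate. If the sense of induction is the reverse, the equally available (R)-ligand is used.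
- The descriptor at C4 changes from S to R in step 10 only because the CIP ranking changes. The spatial arrangement stays the same.

Step 1
Reactants: 1 4-hydroxybenzaldehyde
Product: 2 4-(TBSO)benzaldehyde
Conditions: TBSCl, imidazole, DMF, rt
Reagents that add atoms: tert-butyldimethylsilyl chloride CC(C)(C)[Si](C)(C)Cl
Why: Imidazole-promoted silylation of a phenol is routine and removes the acidic OH before the Grignard step.

Step 2
Reactants: 2 4-(TBSO)benzaldehyde; 3 vinylmagnesium bromide
Product: 4 rac-1-Ar-prop-2-en-1-ol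
Conditions: CH2=CHMgBr, THF, −78 → 0 °C; then H2O
Reagents that add atoms: none
Why: Grignard 1,2-addition to an aryl aldehyde, in which the carbinol centre is left racemic on purpose because the next step is enantioconvergent.

Step 3
Reactants: 4 rac-1-Ar-prop-2-en-1-ol; 5 trimethyl orthoacetate
Product: 7 methyl (S)-3-Ar-pent-4-enoate, via 1,1-dimethoxyethene 6 (not isolated)
Conditions: [Ir(cod)Cl]2 (3 mol %), (S)-L (12 mol %), Zn(OTf)2 (10 mol %), MeC(OMe)3 (5 equiv), 1,4-dioxane, rt
Reagents that add atoms: none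
Why: Iridium-catalysed enantioconvergent allylic substitution of a racemic branched aryl allylic alcohol, in the documented variant where the orthoacetate stands in for the methyl acetate enolate: acid ionises both enantiomers of 4 to one (η3-allyl)iridium complex of the chiral phosphoramidite–olefin ligand, and ketene acetal 6 attacks the aryl-bearing terminus on the face the ligand leaves open, which sets C4.

Step 4
Reactants: 7 methyl (S)-3-Ar-pent-4-enoate; 8 methacrolein
Product: 9 methyl (3S,4E)-3-Ar-5-methyl-6-oxohex-4-enoate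
Conditions: second-generation Hoveyda–Grubbs catalyst (5 mol %), methacrolein (8 equiv), 1,4-benzoquinone (10 mol %), CH2Cl2, 40 °C
Reagents that add atoms: none
Why: Olefin cross-metathesis of a terminal alkene with the 1,1-disubstituted partner methacrolein should give the conjugated trisubstituted (E)-enal under thermodynamic control, without base or an enolisable carbonyl at C4, while benzoquinone holds back ruthenium hydride isomerisation.

Step 5
Reactants: 9 methyl (3S,4E)-3-Ar-5-methyl-6-oxohex-4-enoate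
Product: 10 methyl (3S,4E)-3-Ar-6-hydroxy-5-methylhept-4-enoate (both C6 epimers)
Conditions: MeMgBr (1.1 equiv), THF, −78 °C; then H2O
Reagents that add atoms: methylmagnesium bromide C[Mg]Br
Why: Grignard 1,2-addition, in which the aldehyde reacts far faster than the methyl ester at −78 °C, and the uncontrolled new carbinol centre is erased in step 6.

Step 6
Reactants: 10 methyl (3S,4E)-3-Ar-6-hydroxy-5-methylhept-4-enoate
Product: 11 methyl (3S,4E)-3-Ar-5-methyl-6-oxohept-4-enoate
Conditions: Dess–Martin periodinane, CH2Cl2, 0 °C → rt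
Reagents that add atoms: none
Why: Dess–Martin oxidation of a secondary allylic alcohol runs close to neutrality, so the alkene geometry and the γ-stereocentre C4 are not disturbed.

Step 7
Reactants: 11 methyl (3S,4E)-3-Ar-5-methyl-6-oxohept-4-enoate
Product: 13 methyl (3S,4E)-7-diazo-5-methyl-6-oxo-3-Ar-hept-4-enoate, via trifluoroacetyl diketone 12 (not isolated)
Conditions: LiN(SiMe3)2 (1.1 equiv), THF, −78 °C; CF3CO2CH2CF3; 5% aq HCl wash; then 4-AcNHC6H4SO2N3, Et3N, H2O (1 equiv), MeCN, rt
Reagents that add atoms: 4-acetamidobenzenesulfonyl azide CC(=O)Nc1ccc(cc1)S(=O)(=O)N=[N+]=[N-]; 2,2,2-trifluoroethyl trifluoroacetate O=C(OCC(F)(F)F)C(F)(F)F (its CF3CO group stays only in 12)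
Why: Detrifluoroacetylative diazo transfer: the amide base takes a proton from the α'-methyl group under kinetic control (faster than from the ester CH2 or from C4), trifluoroacetylation makes that carbon acidic enough for Et3N, and the sulfonyl azide delivers N2 while the trifluoroacetyl group leaves on the sulfonamide, a sequence designed for α,β-unsaturated methyl ketones.

Step 8
Reactants: 14 trimethylsilylacetylene; 15 triisopropylsilyl trifluoromethanesulfonate
Product: 18 triisopropyl{[(trimethylsilyl)ethynyl]oxy}silane, via lithium trimethylsilylacetylide 16 (not isolated), via lithium silylynolate 17 (not isolated)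
Conditions: nBuLi, THF, −78 °C; LiOOtBu (from tBuOOH and LiN(SiMe3)2), −78 → 0 °C; TIPSOTf, −78 → 0 °C
Reagents that add atoms: tert-butyl hydroperoxide CC(C)(C)OO
Why: Electrophilic oxygenation of a lithium acetylide by lithium tert-butyl peroxide gives ynolate 17, which the bulky triflate 15 silylates on oxygen because C-silylation next to SiMe3 is too crowded.

Step 9
Reactants: 18 triisopropyl{[(trimethylsilyl)ethynyl]oxy}silane
Product: 19 (triisopropylsilyloxy)ethyne
Conditions: K2CO3 (10 mol %), MeOH, 0 °C; pentane extraction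
Reagents that add atoms: none
Why: Carbonate-catalysed methanolysis of an alkynyl–SiMe3 bond (protodesilylation of an alkynylsilane) is fast at 0 °C, whereas the O–Si(iPr)3 bond is shielded and the electron-rich triple bond does not add methoxide.

Step 10
Reactants: 13 methyl (3S,4E)-7-diazo-5-methyl-6-oxo-3-Ar-hept-4-enoate; 19 (triisopropylsilyloxy)ethyne
Product: 24 methyl (R)-3-[2-hydroxy-6-methyl-4-(TIPSO)phenyl]-3-Ar-propanoate, via vinylketene 20 (not isolated), via alkenylcyclobutenone 21 (not isolated), via dienylketene 22 (not isolated), via cyclohexadienone 23 (not isolated)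
Conditions: 19 (1.5 equiv), hν (254 nm, quartz), degassed ClCH2CH2Cl, rt; then 80 °C
Reagents that add atoms: none
Why: Light expels N2 from 13 and the alkenyl group migrates (Wolff rearrangement) to give vinylketene 20, whose carbonyl carbon (C8a) is attacked by the nucleophilic terminal carbon of 19 (C8) while the ketene CH (C6) closes onto the oxygen-bearing alkyne carbon (C7), a (2+2) cycloaddition leading to the 4-alkenylcyclobutenone 21. At 80 °C 21 opens by a four-electron conrotatory electrocyclic reaction that breaks the transient C6–C8a bond, and dienylketene 22 then forms C4a–C8a by a six-electron disrotatory electrocyclic closure, the only lasting ring closure of the step, after which dienone 23 tautomerises to phenol 24. This is the Danheiser benzannulation in its diazo ketone form, known for unsaturated diazo ketones and siloxyalkynes as a route to resorcinol monosilyl ethers. No lasting stereocentre is made, since the sp3 ring carbons of 21 and 23 vanish on aromatisation, and C4 lies one bond outside the reacting π system and keeps its configuration. The selectivity needed is the orientation of the ketene–alkyne addition, which the oxygen polarisation of 19 secures, so that OTIPS ends on C7, H on C8 and the free OH on C8a beside the ester arm. The (E) geometry of 13 holds C4–H away from the ketene carbon so that a 1,5-hydrogen shift should not compete, and the excess of 19 limits acylation of 24 by 20.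

Step 11
Reactants: 24 methyl (R)-3-[2-hydroxy-6-methyl-4-(TIPSO)phenyl]-3-Ar-propanoate
Product: 25 methyl (R)-3-[3-bromo-6-hydroxy-2-methyl-4-(TIPSO)phenyl]-3-Ar-propanoate
Conditions: NBS (1.0 equiv), MeCN, −20 → 0 °C, dark
Reagents that add atoms: N-bromosuccinimide O=C1CCC(=O)N1Br
Why: Electrophilic aromatic bromination with NBS in MeCN goes para to a free phenol: C6 is para to C8a–OH and ortho to C7–O, the position that orcinol-type rings use, whereas C8 lies between two oxygens and the monosilyloxy ring D is far less activated.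

Step 12
Reactants: 25 methyl (R)-3-[3-bromo-6-hydroxy-2-methyl-4-(TIPSO)phenyl]-3-Ar-propanoate
Product: 26 (R)-6-bromo-4-Ar-5-methyl-7-(TIPSO)chroman-2-one
Conditions: TsOH·H2O (10 mol %), 4 Å MS, toluene, 80 °C
Reagents that add atoms: none
Why: Acid-catalysed intramolecular transesterification closes the six-membered lactone (6-exo-trig attack of C8a–OH on the ester), helped by the buttressing C5 methyl and C4 aryl groups, and it masks phenol and carboxyl together while aryl silyl ethers tolerate catalytic TsOH.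

Step 13
Reactants: 26 (R)-6-bromo-4-Ar-5-methyl-7-(TIPSO)chroman-2-one; 27 tributyl(1-ethoxyvinyl)stannane
Product: 29 (R)-6-acetyl-4-Ar-5-methyl-7-(TIPSO)chroman-2-one, via ethoxyvinyl arene 28 (not isolated)
Conditions: Pd(PPh3)4 (5 mol %), toluene, 110 °C; then 1 M HCl, THF, rt
Reagents that add atoms: water O
Why: Stille coupling, in which zerovalent palladium inserts into the C6–Br bond and tin hands over the small α-ethoxyvinyl group under neutral conditions that spare the lactone and silyl ethers, followed by mild acid hydrolysis of enol ether 28 to the acetyl group.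

Step 14
Reactants: 29 (R)-6-acetyl-4-Ar-5-methyl-7-(TIPSO)chroman-2-one
Product: 30 (R)-4-Ar-5-methyl-7-(TIPSO)-6-[1-(trimethylsilyloxy)vinyl]chroman-2-one
Conditions: TMSOTf (1.2 equiv), Et3N, CH2Cl2, 0 °C; cold NaHCO3 wash, used crude
Reagents that add atoms: trimethylsilyl trifluoromethanesulfonate C[Si](C)(C)OS(=O)(=O)C(F)(F)F
Why: Soft enolisation–silylation of a methyl ketone that has only one enolisable side and reacts faster than the lactone CH2 when the triflate is kept near one equivalent.

Step 15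
Reactants: 30 (R)-4-Ar-5-methyl-7-(TIPSO)-6-[1-(trimethylsilyloxy)vinyl]chroman-2-one; 31 malonyl dichloride
Product: 33 (R)-6-(4-hydroxy-2-oxo-2H-pyran-6-yl)-4-Ar-5-methyl-7-(TIPSO)chroman-2-one, via dioxopentanoyl chloride 32 (not isolated)
Conditions: ClCOCH2COCl (1.05 equiv), Et2O, −78 °C → rt
Reagents that add atoms: none
Why: Acylation–cyclisation of a silyl enol ether with malonyl dichloride, the known route from aryl methyl ketone enol silanes to 6-aryl-4-hydroxy-2-pyranones: C5' attacks one acyl chloride with loss of Me3SiCl to give 32, whose aryl ketone enol oxygen closes on the second acyl chloride (6-exo-trig O-acylation) under base-free conditions that spare the lactone.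

Step 16
Reactants: 33 (R)-6-(4-hydroxy-2-oxo-2H-pyran-6-yl)-4-Ar-5-methyl-7-(TIPSO)chroman-2-one
Product: 34 (R)-6-(4-methoxy-2-oxo-2H-pyran-6-yl)-4-Ar-5-methyl-7-(TIPSO)chroman-2-one
Conditions: Me2SO4 (1.1 equiv), K2CO3 (1.1 equiv), dry acetone, rt
Reagents that add atoms: dimethyl sulfate COS(=O)(=O)OC
Why: O-alkylation of the vinylogous acid, in which only the acidic 4'-OH is deprotonated and dimethyl sulfate in acetone gives the 4-methoxy-2-pyranone rather than the 2-methoxy-4-pyranone isomer, as it does with triacetic acid lactone.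

Step 17
Reactants: 34 (R)-6-(4-methoxy-2-oxo-2H-pyran-6-yl)-4-Ar-5-methyl-7-(TIPSO)chroman-2-one
Product: 35 (R)-7-hydroxy-4-(4-hydroxyphenyl)-6-(4-methoxy-2-oxo-2H-pyran-6-yl)-5-methylchroman-2-one
Conditions: Bu4NF, AcOH (1:1, 2.5 equiv each), THF, 0 °C
Reagents that add atoms: none
Why: Fluoride cleavage of both aryl silyl ethers, with acetic acid buffering the phenoxides so that neither the aryl lactone nor the pyranone is opened and C4 is not touched.

**Compound list**
1 | 4-hydroxybenzaldehyde | O=Cc1ccc(O)cc1 | starting material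
2 | 4-(tert-butyldimethylsilyloxy)benzaldehyde | O=Cc1ccc(O[Si](C)(C)C(C)(C)C)cc1 | intermediate
3 | vinylmagnesium bromide | C=C[Mg]Br | starting material
4 | rac-1-[4-(tert-butyldimethylsilyloxy)phenyl]prop-2-en-1-ol | C=CC(O)c1ccc(O[Si](C)(C)C(C)(C)C)cc1 | intermediate
5 | trimethyl orthoacetate | CC(OC)(OC)OC | starting material
6 | 1,1-dimethoxyethene | C=C(OC)OC | intermediate
7 | methyl (S)-3-[4-(tert-butyldimethylsilyloxy)phenyl]pent-4-enoate | C=C[C@@H](c1ccc(O[Si](C)(C)C(C)(C)C)cc1)CC(=O)OC | intermediate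
8 | methacrolein | C=C(C)C=O | starting material
9 | methyl (3S,4E)-3-[4-(tert-butyldimethylsilyloxy)phenyl]-5-methyl-6-oxohex-4-enoate | O=C/C(C)=C/[C@@H](c1ccc(O[Si](C)(C)C(C)(C)C)cc1)CC(=O)OC | intermediate
10 | methyl (3S,4E)-3-[4-(tert-butyldimethylsilyloxy)phenyl]-6-hydroxy-5-methylhept-4-enoate, both C6 epimers | CC(O)/C(C)=C/[C@@H](c1ccc(O[Si](C)(C)C(C)(C)C)cc1)CC(=O)OC | intermediate
11 | methyl (3S,4E)-3-[4-(tert-butyldimethylsilyloxy)phenyl]-5-methyl-6-oxohept-4-enoate | CC(=O)/C(C)=C/[C@@H](c1ccc(O[Si](C)(C)C(C)(C)C)cc1)CC(=O)OC | intermediate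
12 | methyl (3S,4E)-3-[4-(tert-butyldimethylsilyloxy)phenyl]-9,9,9-trifluoro-5-methyl-6,8-dioxonon-4-enoate | O=C(CC(=O)/C(C)=C/[C@@H](c1ccc(O[Si](C)(C)C(C)(C)C)cc1)CC(=O)OC)C(F)(F)F | intermediate
13 | methyl (3S,4E)-7-diazo-5-methyl-6-oxo-3-[4-(tert-butyldimethylsilyloxy)phenyl]hept-4-enoate | [N-]=[N+]=CC(=O)/C(C)=C/[C@@H](c1ccc(O[Si](C)(C)C(C)(C)C)cc1)CC(=O)OC | intermediate
14 | trimethylsilylacetylene | C#C[Si](C)(C)C | starting material
15 | triisopropylsilyl trifluoromethanesulfonate | CC(C)[Si](OS(=O)(=O)C(F)(F)F)(C(C)C)C(C)C | starting material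
16 | lithium (trimethylsilyl)acetylide | [Li]C#C[Si](C)(C)C | intermediate
17 | lithium 2-(trimethylsilyl)ethynolate | [Li+].[O-]C#C[Si](C)(C)C | intermediate
18 | triisopropyl{[(trimethylsilyl)ethynyl]oxy}silane | C[Si](C)(C)C#CO[Si](C(C)C)(C(C)C)C(C)C | intermediate
19 | (triisopropylsilyloxy)ethyne | C#CO[Si](C(C)C)(C(C)C)C(C)C | intermediate
20 | methyl (3S,4E)-3-[4-(tert-butyldimethylsilyloxy)phenyl]-5-methyl-7-oxohepta-4,6-dienoate (vinylketene) | O=C=C/C(C)=C/[C@@H](c1ccc(O[Si](C)(C)C(C)(C)C)cc1)CC(=O)OC | intermediate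
21 | methyl (3S,4E)-3-[4-(tert-butyldimethylsilyloxy)phenyl]-5-[4-oxo-2-(triisopropylsilyloxy)cyclobut-2-en-1-yl]hex-4-enoate, both ring epimers | O=C1C=C(O[Si](C(C)C)(C(C)C)C(C)C)C1/C(C)=C/[C@@H](c1ccc(O[Si](C)(C)C(C)(C)C)cc1)CC(=O)OC | intermediate
22 | methyl (3S,4E,6E)-3-[4-(tert-butyldimethylsilyloxy)phenyl]-5-methyl-9-oxo-7-(triisopropylsilyloxy)nona-4,6,8-trienoate (dienylketene) | O=C=C/C(O[Si](C(C)C)(C(C)C)C(C)C)=C\C(C)=C\[C@@H](c1ccc(O[Si](C)(C)C(C)(C)C)cc1)CC(=O)OC | intermediate
23 | methyl (3S)-3-[4-(tert-butyldimethylsilyloxy)phenyl]-3-[2-methyl-6-oxo-4-(triisopropylsilyloxy)cyclohexa-2,4-dien-1-yl]propanoate | O=C1C=C(O[Si](C(C)C)(C(C)C)C(C)C)C=C(C)C1[C@@H](c1ccc(O[Si](C)(C)C(C)(C)C)cc1)CC(=O)OC | intermediate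
24 | methyl (R)-3-[4-(tert-butyldimethylsilyloxy)phenyl]-3-[2-hydroxy-6-methyl-4-(triisopropylsilyloxy)phenyl]propanoate | Cc1cc(O[Si](C(C)C)(C(C)C)C(C)C)cc(O)c1[C@@H](c1ccc(O[Si](C)(C)C(C)(C)C)cc1)CC(=O)OC | intermediate
25 | methyl (R)-3-[3-bromo-6-hydroxy-2-methyl-4-(triisopropylsilyloxy)phenyl]-3-[4-(tert-butyldimethylsilyloxy)phenyl]propanoate | Cc1c(Br)c(O[Si](C(C)C)(C(C)C)C(C)C)cc(O)c1[C@@H](c1ccc(O[Si](C)(C)C(C)(C)C)cc1)CC(=O)OC | intermediate
26 | (R)-6-bromo-4-[4-(tert-butyldimethylsilyloxy)phenyl]-5-methyl-7-(triisopropylsilyloxy)chroman-2-one | Brc1c(O[Si](C(C)C)(C(C)C)C(C)C)cc2c(c1C)[C@@H](c1ccc(O[Si](C)(C)C(C)(C)C)cc1)CC(=O)O2 | intermediate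
27 | tributyl(1-ethoxyvinyl)stannane | CCCC[Sn](CCCC)(CCCC)C(=C)OCC | starting material
28 | (R)-4-[4-(tert-butyldimethylsilyloxy)phenyl]-6-(1-ethoxyvinyl)-5-methyl-7-(triisopropylsilyloxy)chroman-2-one | C=C(OCC)c1c(O[Si](C(C)C)(C(C)C)C(C)C)cc2c(c1C)[C@@H](c1ccc(O[Si](C)(C)C(C)(C)C)cc1)CC(=O)O2 | intermediate
29 | (R)-6-acetyl-4-[4-(tert-butyldimethylsilyloxy)phenyl]-5-methyl-7-(triisopropylsilyloxy)chroman-2-one | CC(=O)c1c(O[Si](C(C)C)(C(C)C)C(C)C)cc2c(c1C)[C@@H](c1ccc(O[Si](C)(C)C(C)(C)C)cc1)CC(=O)O2 | intermediate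
30 | (R)-4-[4-(tert-butyldimethylsilyloxy)phenyl]-5-methyl-7-(triisopropylsilyloxy)-6-[1-(trimethylsilyloxy)vinyl]chroman-2-one | C=C(O[Si](C)(C)C)c1c(O[Si](C(C)C)(C(C)C)C(C)C)cc2c(c1C)[C@@H](c1ccc(O[Si](C)(C)C(C)(C)C)cc1)CC(=O)O2 | intermediate
31 | malonyl dichloride | O=C(Cl)CC(=O)Cl | starting material
32 | 5-{(R)-4-[4-(tert-butyldimethylsilyloxy)phenyl]-5-methyl-2-oxo-7-(triisopropylsilyloxy)chroman-6-yl}-3,5-dioxopentanoyl chloride | O=C(Cl)CC(=O)CC(=O)c1c(O[Si](C(C)C)(C(C)C)C(C)C)cc2c(c1C)[C@@H](c1ccc(O[Si](C)(C)C(C)(C)C)cc1)CC(=O)O2 | intermediate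
33 | (R)-4-[4-(tert-butyldimethylsilyloxy)phenyl]-6-(4-hydroxy-2-oxo-2H-pyran-6-yl)-5-methyl-7-(triisopropylsilyloxy)chroman-2-one | Oc1cc(-c2c(O[Si](C(C)C)(C(C)C)C(C)C)cc3c(c2C)[C@@H](c2ccc(O[Si](C)(C)C(C)(C)C)cc2)CC(=O)O3)oc(=O)c1 | intermediate
34 | (R)-4-[4-(tert-butyldimethylsilyloxy)phenyl]-6-(4-methoxy-2-oxo-2H-pyran-6-yl)-5-methyl-7-(triisopropylsilyloxy)chroman-2-one | COc1cc(-c2c(O[Si](C(C)C)(C(C)C)C(C)C)cc3c(c2C)[C@@H](c2ccc(O[Si](C)(C)C(C)(C)C)cc2)CC(=O)O3)oc(=O)c1 | intermediate
35 | (R)-7-hydroxy-4-(4-hydroxyphenyl)-6-(4-methoxy-2-oxo-2H-pyran-6-yl)-5-methylchroman-2-one (CNP0207475.1) | COc1cc(-c2c(O)cc3c(c2C)[C@@H](c2ccc(O)cc2)CC(=O)O3)oc(=O)c1 | target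

**Totals**
Total steps: 17. Longest linear sequence: 15 (steps 1–7 and 10–17). Steps 8 and 9 form a two-step side branch.

**Steps most likely to fail**

Step 10.
- Light may isomerise the enone double bond before or after loss of N2. That brings C4–H within reach of the ketene carbon, so a 1,5-hydrogen shift could drain material.
- The newly formed phenol may be acylated by unreacted ketene.
- The terminal siloxyalkyne may be consumed by traces of acid before it can add.
- Fallback: it sets out from 13 and returns at 24. The ketene is made in the dark and the cycloaddition is separated from the electrocyclic cascade.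
- Silver-catalysed Wolff rearrangement of 13 (AgO2CPh, Et3N, THF/H2O) would give (3E,5S)-7-methoxy-3-methyl-7-oxo-5-[4-(tert-butyldimethylsilyloxy)phenyl]hept-3-enoic acid F1.
- Oxalyl chloride with catalytic DMF would convert F1 into methyl (3S,4E)-7-chloro-5-methyl-7-oxo-3-[4-(tert-butyldimethylsilyloxy)phenyl]hept-4-enoate F2.
- Slow addition of Et3N to F2 and 19 in CH2Cl2 would generate 20 by dehydrochlorination.
- Cyclobutenone 21 is then isolated and heated on its own in toluene to give 24.

Step 4.
- Turnover may be slow because both olefins are hindered.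
- Ruthenium hydrides may move the double bond into conjugation with ring D, which removes C4 as a stereocentre.
- Fallback: it sets out from 7 and returns at 11, bypassing steps 5 and 6.
- Ozonolysis (O3, CH2Cl2, −78 °C; Me2S) would give methyl (R)-4-oxo-3-[4-(tert-butyldimethylsilyloxy)phenyl]butanoate F3.
- F3 is not stored. It is treated at once with commercial 3-(triphenylphosphoranylidene)butan-2-one in toluene (Wittig olefination) to give the (E)-enone 11.
- The cost is passage through an enolisable α-aryl aldehyde, so the enantiomeric purity of 11 has to be checked.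

Step 15.
- Liberated HCl may protodesilylate the enol silane faster than the hindered system is C-acylated.
- A second acylation at C3' of the new pyranone may follow.
- Fallback: it sets out from 26 and returns at 34, bringing in the pyranone ring intact by cross-coupling.
- Miyaura borylation of 26 (B2pin2, KOAc, PdCl2(dppf), dioxane, 90 °C) would give (R)-4-[4-(tert-butyldimethylsilyloxy)phenyl]-5-methyl-6-(4,4,5,5-tetramethyl-1,3,2-dioxaborolan-2-yl)-7-(triisopropylsilyloxy)chroman-2-one F4.
- The coupling partner would be made from 31 as follows.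
  - Thermal self-condensation gives 6-chloro-4-hydroxy-2-oxo-2H-pyran-3-carbonyl chloride F5.
  - Hydrolysis gives 6-chloro-4-hydroxy-2-oxo-2H-pyran-3-carboxylic acid F6.
  - Decarboxylation gives 6-chloro-4-hydroxy-2H-pyran-2-one F7.
  - O-methylation (Me2SO4, K2CO3, acetone) gives 6-chloro-4-methoxy-2H-pyran-2-one F8.
- Suzuki–Miyaura coupling of F4 and F8 (Pd(OAc)2, SPhos, K3PO4, toluene, 80 °C) would give 34.

**Further compounds**
F1 | step 10 | (3E,5S)-7-methoxy-3-methyl-7-oxo-5-[4-(tert-butyldimethylsilyloxy)phenyl]hept-3-enoic acid | OC(=O)C/C(C)=C/[C@@H](c1ccc(O[Si](C)(C)C(C)(C)C)cc1)CC(=O)OC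
F2 | step 10 | methyl (3S,4E)-7-chloro-5-methyl-7-oxo-3-[4-(tert-butyldimethylsilyloxy)phenyl]hept-4-enoate | ClC(=O)C/C(C)=C/[C@@H](c1ccc(O[Si](C)(C)C(C)(C)C)cc1)CC(=O)OC
F3 | step 4 | methyl (R)-4-oxo-3-[4-(tert-butyldimethylsilyloxy)phenyl]butanoate | O=C[C@@H](c1ccc(O[Si](C)(C)C(C)(C)C)cc1)CC(=O)OC
F4 | step 15 | (R)-4-[4-(tert-butyldimethylsilyloxy)phenyl]-5-methyl-6-(4,4,5,5-tetramethyl-1,3,2-dioxaborolan-2-yl)-7-(triisopropylsilyloxy)chroman-2-one | CC1(C)OB(OC1(C)C)c1c(O[Si](C(C)C)(C(C)C)C(C)C)cc2c(c1C)[C@@H](c1ccc(O[Si](C)(C)C(C)(C)C)cc1)CC(=O)O2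
F5 | step 15 | 6-chloro-4-hydroxy-2-oxo-2H-pyran-3-carbonyl chloride | O=C(Cl)c1c(O)cc(Cl)oc1=O
F6 | step 15 | 6-chloro-4-hydroxy-2-oxo-2H-pyran-3-carboxylic acid | O=C(O)c1c(O)cc(Cl)oc1=O
F7 | step 15 | 6-chloro-4-hydroxy-2H-pyran-2-one | Oc1cc(Cl)oc(=O)c1
F8 | step 15 | 6-chloro-4-methoxy-2H-pyran-2-one | COc1cc(Cl)oc(=O)c1
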